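## Structural features

The target is a 2,3,4,7-tetrahydrooxepine (ring atoms O1, C2, C3, C4, C5=C6, C7) joined through C6 to a five-carbon chain, CH2CH2CH=C(CH3)CH2O, whose E-configured allylic oxygen is acylated by (E)-4-hydroxycinnamic acid. C2 is the only stereocentre: a fully substituted carbon bonded to O1, a free carboxyl group, the ring methylene C3 and a CH2C(=O)Ar arm (Ar = 2,5-dihydroxyphenyl), with the S configuration (O1 > CO2H > CH2C(=O)Ar > C3). No stereocentre stands next to it, so the stereochemical task is this one centre, two E alkenes and the position of the ring alkene. The aryl ketone is β to O1, so any enolate of it can expel O1, open the ring and destroy the configuration at C2; base must be kept away from every intermediate that contains this ketone. Also fragile are the hydroquinone (oxidation), the allylic cinnamate (acyl transfer, ionisation by zerovalent palladium) and the two trisubstituted alkenes (strong acid). A less obvious weakness is that the C2 carboxyl sits 1,4 to the oxygenated carbon of the arm, so a hydroxyl or alkoxide on that carbon can close a five-membered lactone onto any unhindered C2 ester. The real difficulty is the seven-membered cyclic ether with a trisubstituted alkene at a fixed place and a carbon substituent at C6, built beside a quaternary α-alkoxy acid centre. The key step exploits the fact that C6 lies between C5 and the OCH2 carbon C7: without C6 the ring is a six-membered enol ether C5=C7–O1, to which C6 can be returned as a dihalocarbene carbon that brings a bromine as the handle for the side chain.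

## Logic of the disconnections

35 ⇒ 33 (through 34). The O–C(CH3)3 bond of the C2 ester and the two aryl O–Si bonds are cut last. The acid and the hydroquinone stay masked until nothing else remains to be done, and both can be released without base. The demand is that the forward conditions are acidic only and brief, so that the allylic ester and the alkenes survive.

33 ⇒ 31 + 32, and 31 ⇒ 30. The bond between the allylic CH2 and the carboxylate oxygen is cut, then an O–Si bond. The cinnamate cannot pass organomagnesium, organozinc or zerovalent palladium steps, so it is attached after them, and 32 is used without protection. The demand is an esterification that activates the alcohol rather than the acid and uses no base, and a desilylation that distinguishes an alkyl silyl ether from two aryl silyl ethers.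

30 ⇒ 25 + 28 (through 29); 28 ⇒ 27 ⇒ 26. The C6–CH2 bond between the ring alkene and the side chain is cut. The bromine that the ring enlargement leaves on C6 is the natural handle, and the side chain becomes a five-carbon bromide made in two steps from 26. The demand is an sp2–sp3 coupling that beats β-hydride elimination and tolerates a ketone and two esters, which points to an alkylzinc reagent, and an allylic oxidation of 26 that gives only the E alcohol.

25 ⇒ 24 ⇒ 20 + 22 (through 23); 22 ⇒ 21; 20 ⇒ 19 ⇒ 18. The aryl–carbonyl carbon bond is cut and the arm carbon is taken back to a silyl-protected alcohol. The ketone must not exist during the base-mediated carbene step, so it is built afterwards, and the arene comes from 21 in one step. The demand is that the free alcohol 19 and the magnesium alkoxide of 24 do not lactonise onto the C2 ester. This is why the ester is tert-butyl rather than a primary silylethyl ester, which would be exposed to five-membered lactonisation at 9, 19 and 24.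

18 ⇒ 17. The C7–H bond is replaced by C7–OCH3. The acetal is the form in which the ring enlargement delivers C7. The demand is hydride delivery to C7 and not to C5 of the allyl cation.

17 ⇒ 15 (through 16). The C5–C6 and C6–C7 bonds are cut and C6 is removed, which contracts the oxepine to a 3,4-dihydro-2H-pyran. A seven-membered ring with a placed alkene and a placed halogen is traded for a six-membered enol ether whose quaternary centre is already complete. The demand is a precursor with nothing that tert-butoxide or silver ion can attack: no ketone, an ester without α-hydrogen that cannot be transesterified, and an arm silyl ether bulky enough to survive the silver and Lewis acid steps, which is why it is the diphenyl(tert-butyl)silyl ether.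

15 ⇒ 13 ⇒ 10 (through 14, 12 and 11); 10 ⇒ 9 ⇒ 8. The enol ether is traced to a lactol and the lactol to a terminal alkene, then the arm O–Si bond and the thioester are taken back. C7 reaches the aldehyde level by alkene cleavage, so no hydride reagent has to choose between a lactone and the C2 ester. The demand is a thioester reduction that leaves the ester alone.

8 ⇒ 4 + 6 (through 7); 4 ⇒ 1 + 2 (through 3); 6 ⇒ 5. The C2–CH2 bond of the arm and then the C2–C3 bond are cut. A chelating α-keto ester and an acetate-type silyl ketene thioacetal allow the single stereocentre to be set by a catalytic aldol addition, and everything is reduced to four simple commercial compounds. The demand is high facial selectivity on a keto ester that carries a longer chain than a pyruvate.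

## Other disconnections considered

Alternative 1: The cut is C2–C3, made after O1 and the C2 carboxyl have been tied into an acetal at C7.
- Forward step: (R)-malic acid A3 and the (Z)-iodo enal A4 are condensed to the cis-dioxolanone A2. A lithium amide forms the dioxolanone enolate, and the tethered primary iodide alkylates it on the face of the acetal substituent to give the bridged acetal lactone A1, in which the oxepine ring and the S centre are complete.
- In its favour: the stereocentre comes from the chiral pool without a catalyst. The C6 chain is in place before the ring exists, so no coupling at a ring halide is needed (better than the chosen plan). The arm is already a carboxylic acid and is distinguished from the C2 carboxyl, which is locked in the lactone (better than the chosen plan, which reduces a thioester in step 4 and re-oxidises the same carbon in steps 11 and 14). C7 ends as an acetal carbon that a silane can reduce as in step 9 (equal).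
- Against it here: once the enolate is formed the acetal carbon is the only stereochemical information left, so the enantiomeric purity of A1 cannot exceed the cis/trans purity of A2. An α-branched conjugated enal is a poor partner for a strongly cis-selective acetalisation and may lose its Z geometry under the acid required. Dioxolanone enolates are short-lived above about −30 °C, whereas a 7-exo-tet closure by an unactivated iodide through a bridged transition state is slow; E2 loss of HI and intermolecular alkylation compete, and the free acid arm requires a dianion.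
- Comparison: in mechanism the alternative closes the ring end to end by SN2 with the entropic cost of a seven-membered ring, whereas the chosen plan enlarges an existing ring by a pericyclic opening (advantage to the chosen plan). In step economy the two are about equal: A4 with its Z trisubstituted alkene should cost roughly what the chosen plan spends on 15, and the steps after A1 are fewer than those after 17.

Alternative 2: The cut is C6–C7, with C7 supplied by the methylene of an alkoxymethyl ether on the tertiary oxygen.
- Forward step: a tin-based Lewis acid ionises the MEM ether A6 to the O1=CH2 cation, which attacks the silicon-bearing carbon of the (Z)-vinylsilane. Loss of the silyl group gives the oxepine thioester A5 with the alkene held at C5=C6.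
- In its favour: oxocarbenium–vinylsilane cyclisation to tetrahydrooxepines is an established reaction class. Silicon fixes the alkene position as reliably as the carbene carbon does in step 8 (equal). C7 arrives at the right oxidation level, so step 9 has no counterpart (better). The side chain with its cinnamate and the thioester arm of the aldol are carried through, so the aryl ketone can be made by one palladium-catalysed thioester coupling and steps 10 to 19 shrink to two or three operations (better in convergence and redox economy). C2 can be set by the same aldol as in step 3 (equal).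
- Against it here: the tertiary hydroxyl beside an ester is hindered and electron-poor, so both its alkoxymethylation and the ionisation to a cation destabilised by the geminal ester are demanding. The Lewis acid must spare a thioester, a silylethyl ester, an allylic cinnamate, an aryl silyl ether and a second trisubstituted alkene that can act as a competing π-nucleophile, and protodesilylation is the usual side reaction. A6 needs a stereodefined trisubstituted (Z)-vinylsilane that already carries the whole side chain and must be in place before the aldol, so the most valuable fragment travels the longest sequence.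
- Comparison: mechanistically this is a cationic 7-endo closure end to end, against ring enlargement in the chosen plan. In step economy it is probably a few steps shorter if the vinylsilane is accessible in about six steps, otherwise equal.

Alternative 3: The cut is O1–C2.
- Forward step: a quinine- or quinidine-derived bifunctional squaramide (the pseudoenantiomer that delivers (S)-A7) activates the enone of the hydroxy enone ester A8 by hydrogen bonding while its amine guides the C7 hydroxyl onto C2 (7-exo-trig oxa-Michael addition). This closes the ring and creates the quaternary centre of the protected oxepine A7.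
- In its favour: the whole skeleton is assembled as an open chain by ordinary carbonyl and coupling chemistry. Ring, C–O bond and stereocentre arise in one catalytic step, and A7 is one deprotection from 35, so on paper this is the shortest route (better step economy than the chosen plan). It follows the probable biogenesis, and the ring alkene position is fixed in the acyclic precursor (equal).
- Against it here: the addition must create a fully substituted carbon at a β,β-disubstituted enone whose β-carbon is also the α-carbon of an ester, with an unactivated primary alcohol as nucleophile and a seven-membered ring as product. Each of these lowers rate and driving force. The reaction is the exact reverse of the ring opening that endangers 25 to 35, so conditions that let the ring close also let it reopen and racemise. High selectivity of such catalysts is established mainly for five- and six-membered rings and less substituted acceptors, and the enone geometry of A8 must be single.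
- Comparison: the chosen plan sets C2 by a chelate-controlled aldol on a substrate class of known scope, long before any β-alkoxy ketone exists, and forms the ring irreversibly (advantage to the chosen plan in stereochemical security). It pays for this with a much longer sequence.

Key step: step 8

Remark on the chemistry: the (S,S)-bis(oxazoline) ligand is assumed to direct attack to the si face of the chelated keto ester, as it does for pyruvate esters, which gives S at C2; if the sense proves opposite, the (R,R)-ligand is used.

Remark on the structures: ring numbering, the S descriptor at C2 and the E geometry of both acyclic alkenes were re-derived from the connectivity and needed no correction. TBS = tert-butyldimethylsilyl and TBDPS = tert-butyldiphenylsilyl; oxepine numbering O1 to C7 is used throughout.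

## Steps

Step 1
Reactants: 1 5-bromopent-1-ene; 2 di-tert-butyl oxalate
Product: 4 tert-butyl 2-oxohept-6-enoate, via pent-4-en-1-ylmagnesium bromide 3 (not isolated)
Conditions: Mg, THF, rt; then added to 2 (1.5 equiv), THF, −78 °C; NH4Cl aq
Reagents that add atoms: none
Why: Grignard formation followed by mono-acylation of the oxalate diester by inverse addition at low temperature; the magnesium hemiketal alkoxide and the bulk of the tert-butyl groups stop a second addition, which is a standard α-keto ester synthesis.

Step 2
Reactants: 5 S-ethyl ethanethioate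
Product: 6 1-(ethylsulfanyl)-1-(trimethylsilyloxy)ethene
Conditions: LiN(iPr)2, THF, −78 °C; Me3SiCl, −78 °C → rt; distillation
Reagents that add atoms: chlorotrimethylsilane, C[Si](C)(C)Cl
Why: Kinetic enolisation of the thioester and O-silylation give the silyl ketene thioacetal needed as the Mukaiyama donor; it should be distilled and used at once.

Step 3
Reactants: 4 tert-butyl 2-oxohept-6-enoate; 6 1-(ethylsulfanyl)-1-(trimethylsilyloxy)ethene
Product: 8 tert-butyl (2S)-2-[2-(ethylsulfanyl)-2-oxoethyl]-2-hydroxyhept-6-enoate, via O-trimethylsilyl aldol adduct 7 (not isolated)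
Conditions: Cu(OTf)2 (10 mol%), 2,2′-(propane-2,2-diyl)bis[(4S)-4-tert-butyl-4,5-dihydro-1,3-oxazole] (11 mol%), THF, −78 °C; then 1 M HCl, THF, rt
Reagents that add atoms: none
Why: Enantioselective Mukaiyama aldol addition: the α-keto ester binds divalent copper through both carbonyl oxygens in a square-planar chelate, one tert-butyl group of the C2-symmetric ligand blocks the re face of the ketone, and the silyl ketene thioacetal adds to the si face, which corresponds to S at the new carbinol carbon (the future C2). Dilute acid then cleaves the silyl ether without touching the tert-butyl ester.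

Step 4
Reactants: 8 tert-butyl (2S)-2-[2-(ethylsulfanyl)-2-oxoethyl]-2-hydroxyhept-6-enoate
Product: 9 tert-butyl (2S)-2-hydroxy-2-(2-hydroxyethyl)hept-6-enoate
Conditions: NaBH4, EtOH, 0 °C → rt
Reagents that add atoms: none
Why: Chemoselective borohydride reduction of a thiol ester through the aldehyde to the primary alcohol; the hindered tert-butyl ester and the alkene are inert, and the tert-butyl ester should not accept the new γ-hydroxyl in a lactonisation.

Step 5
Reactants: 9 tert-butyl (2S)-2-hydroxy-2-(2-hydroxyethyl)hept-6-enoate
Product: 10 tert-butyl (2S)-2-[2-(TBDPS-oxy)ethyl]-2-hydroxyhept-6-enoate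
Conditions: TBDPSCl, imidazole, CH2Cl2, 0 °C → rt
Reagents that add atoms: tert-butyl(chloro)diphenylsilane, CC(C)(C)[Si](Cl)(c1ccccc1)c1ccccc1
Why: Silylation of the primary alcohol only, since the tertiary α-hydroxy ester is too hindered; the diphenyl(tert-butyl)silyl ether is chosen for its resistance to the silver and Lewis acid steps 8 and 9.

Step 6
Reactants: 10 tert-butyl (2S)-2-[2-(TBDPS-oxy)ethyl]-2-hydroxyhept-6-enoate
Product: 13 tert-butyl (2S,6RS)-2-[2-(TBDPS-oxy)ethyl]-6-hydroxyoxane-2-carboxylate, via secondary ozonide 11 (not isolated), via hydroxy aldehyde 12 (not isolated)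
Conditions: O3, CH2Cl2, −78 °C; then PPh3, −78 °C → rt
Reagents that add atoms: ozone, [O-][O+]=O
Why: Ozonolysis with reductive work-up cleaves the terminal alkene to the aldehyde, which the tertiary hydroxyl traps as the six-membered lactol; this brings the future C7 to the aldehyde level without a hydride reagent near the ester.

Step 7
Reactants: 13 tert-butyl (2S,6RS)-2-[2-(TBDPS-oxy)ethyl]-6-hydroxyoxane-2-carboxylate
Product: 15 tert-butyl (2S)-2-[2-(TBDPS-oxy)ethyl]-3,4-dihydro-2H-pyran-2-carboxylate, via anomeric mesylate 14 (not isolated)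
Conditions: MsCl, Et3N, THF, 0 °C → 60 °C
Reagents that add atoms: none
Why: Lactol dehydration: sulfonylation of the anomeric hydroxyl, ionisation to the oxocarbenium ion and loss of the adjacent proton to the amine give the cyclic enol ether; C2 takes no part.

Step 8
Reactants: 15 tert-butyl (2S)-2-[2-(TBDPS-oxy)ethyl]-3,4-dihydro-2H-pyran-2-carboxylate
Product: 17 tert-butyl (2S,7RS)-6-bromo-2-[2-(TBDPS-oxy)ethyl]-7-methoxy-2,3,4,7-tetrahydrooxepine-2-carboxylate, via dibromocyclopropane adduct 16 (not isolated)
Conditions: CHBr3, KOtBu, pentane, −20 → 0 °C; filtration through Celite, solvent switch; then AgOTf, 2,6-lutidine, MeOH, 0 °C → rt, dark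
Reagents that add atoms: bromoform, BrC(Br)Br; methanol, CO
Why: KOtBu removes HBr from bromoform by α-elimination, and the singlet dibromocarbene adds in a concerted [2+1] fashion to the enol ether C5=C7, the only electron-rich alkene of 15, forming C5–C6 and C6–C7 in 16; the closest known reaction type is the ring expansion of dihalocarbene adducts of dihydropyrans and glycals to 3-halo-2-alkoxytetrahydrooxepines. The three-membered ring is closed by this cheletropic addition, and the seven-membered ring is not closed end to end but arises when silver removes the endo bromide (the one cis to the six-membered ring) in concert with disrotatory 2π-electrocyclic cleavage of the C5–C7 bond, the ring bonds turning inwards as the Woodward–Hoffmann–DePuy rule requires, so that a cis allyl cation results that fits a seven-membered ring. O1 carries most of the charge at C7, methanol adds there, and 2,6-lutidine takes up the acid, which protects the silyl ether and the tert-butyl ester. The only new stereocentre is the acetal carbon C7; it is not controlled, both epimers are carried on and it is removed in step 9, while the two cyclopropane centres of 16 are destroyed, so the face of carbene addition does not matter. The selectivities needed are chemoselectivity of the carbene (the enol ether is the only nucleophilic π bond), loss of the endo and not the exo bromide (orbital symmetry, since loss of the exo bromide would require a trans alkene in the seven-membered ring) and capture at C7 and not at C5 (stabilisation by O1). C2 is inert because it has no hydrogen and no ketone beside it, and its tert-butyl ester cannot be transesterified by tert-butoxide. AgOTf is used in place of a silver perchlorate promoter, which removes an explosion hazard without changing the chemistry.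

Step 9
Reactants: 17 tert-butyl (2S,7RS)-6-bromo-2-[2-(TBDPS-oxy)ethyl]-7-methoxy-2,3,4,7-tetrahydrooxepine-2-carboxylate
Product: 18 tert-butyl (2S)-6-bromo-2-[2-(TBDPS-oxy)ethyl]-2,3,4,7-tetrahydrooxepine-2-carboxylate
Conditions: Et3SiH, Me3SiOTf (0.3 equiv), CH2Cl2, −78 → −40 °C
Reagents that add atoms: none
Why: Ionic hydrogenation of the acetal: the silyl triflate ionises C7–OCH3 to the O1-stabilised allyl cation, and the silane delivers hydride to C7, the terminus with the larger positive charge (Ferrier-type regiochemistry). This removes the C7 stereocentre and leaves C5=C6 and the C–Br bond in place.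

Step 10
Reactants: 18 tert-butyl (2S)-6-bromo-2-[2-(TBDPS-oxy)ethyl]-2,3,4,7-tetrahydrooxepine-2-carboxylate
Product: 19 tert-butyl (2S)-6-bromo-2-(2-hydroxyethyl)-2,3,4,7-tetrahydrooxepine-2-carboxylate
Conditions: Bu4NF, AcOH (1:1), THF, 0 °C → rt
Reagents that add atoms: none
Why: Fluoride desilylation buffered with acetic acid; the γ-hydroxy tert-butyl ester should be stable to lactonisation under these near-neutral conditions.

Step 11
Reactants: 19 tert-butyl (2S)-6-bromo-2-(2-hydroxyethyl)-2,3,4,7-tetrahydrooxepine-2-carboxylate
Product: 20 tert-butyl (2S)-6-bromo-2-(2-oxoethyl)-2,3,4,7-tetrahydrooxepine-2-carboxylate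
Conditions: Dess–Martin periodinane, NaHCO3, CH2Cl2, 0 °C → rt
Reagents that add atoms: none
Why: Dess–Martin oxidation of the primary alcohol under bicarbonate buffer gives the β-alkoxy aldehyde with no base strong enough for β-elimination; it should be used crude.

Step 12
Reactants: 21 2-bromobenzene-1,4-diol
Product: 22 2-bromo-1,4-bis(TBS-oxy)benzene
Conditions: TBSCl, imidazole, DMF, rt
Reagents that add atoms: tert-butyl(chloro)dimethylsilane, CC(C)(C)[Si](C)(C)Cl
Why: Bis-silylation masks both phenols for the organomagnesium step and the oxidations that follow.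

Step 13
Reactants: 20 tert-butyl (2S)-6-bromo-2-(2-oxoethyl)-2,3,4,7-tetrahydrooxepine-2-carboxylate; 22 2-bromo-1,4-bis(TBS-oxy)benzene
Product: 24 tert-butyl (2S)-2-{2-[2,5-bis(TBS-oxy)phenyl]-2-hydroxyethyl}-6-bromo-2,3,4,7-tetrahydrooxepine-2-carboxylate (both carbinol epimers), via arylmagnesium bromide 23 (not isolated)
Conditions: 22, Mg, LiCl, THF, rt → 40 °C; then 20, THF, −78 → −40 °C; NH4Cl aq
Reagents that add atoms: none
Why: Magnesium insertion gives the aryl Grignard reagent, whose 1,2-addition to the aldehyde at low temperature should be faster than enolisation. The tert-butyl ester neither reacts with the reagent nor lactonises with the magnesium alkoxide, the alkenyl bromide is inert, and the new carbinol centre is removed in step 14.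

Step 14
Reactants: 24 tert-butyl (2S)-2-{2-[2,5-bis(TBS-oxy)phenyl]-2-hydroxyethyl}-6-bromo-2,3,4,7-tetrahydrooxepine-2-carboxylate
Product: 25 tert-butyl (2S)-2-{2-[2,5-bis(TBS-oxy)phenyl]-2-oxoethyl}-6-bromo-2,3,4,7-tetrahydrooxepine-2-carboxylate
Conditions: Dess–Martin periodinane, NaHCO3, CH2Cl2, 0 °C → rt
Reagents that add atoms: none
Why: Dess–Martin oxidation of the benzylic alcohol to the aryl ketone under buffered, non-basic conditions, so the new β-alkoxy ketone is not enolised.

Step 15
Reactants: 26 5-bromo-2-methylpent-2-ene
Product: 27 (2E)-5-bromo-2-methylpent-2-en-1-ol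
Conditions: SeO2 (0.3 equiv), tBuOOH, salicylic acid (cat.), CH2Cl2, rt
Reagents that add atoms: tert-butyl hydroperoxide, CC(C)(C)OO
Why: Allylic oxidation by SeO2 (ene reaction, then [2,3]-sigmatropic shift) attacks the methyl group trans to the chain at the more substituted alkene terminus, which sets the E geometry of the allylic alcohol.

Step 16
Reactants: 27 (2E)-5-bromo-2-methylpent-2-en-1-ol
Product: 28 [(2E)-5-bromo-2-methylpent-2-en-1-yl]oxy(tert-butyl)dimethylsilane
Conditions: TBSCl, imidazole, CH2Cl2, 0 °C → rt
Reagents that add atoms: tert-butyl(chloro)dimethylsilane, CC(C)(C)[Si](C)(C)Cl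
Why: Standard silylation of the primary allylic alcohol; a silyl ether is a poor leaving group, so neither the homoallylic zinc reagent nor zerovalent palladium should ionise it in step 17.

Step 17
Reactants: 25 tert-butyl (2S)-2-{2-[2,5-bis(TBS-oxy)phenyl]-2-oxoethyl}-6-bromo-2,3,4,7-tetrahydrooxepine-2-carboxylate; 28 [(2E)-5-bromo-2-methylpent-2-en-1-yl]oxy(tert-butyl)dimethylsilane
Product: 30 tert-butyl (2S)-2-{2-[2,5-bis(TBS-oxy)phenyl]-2-oxoethyl}-6-[(3E)-4-methyl-5-(TBS-oxy)pent-3-en-1-yl]-2,3,4,7-tetrahydrooxepine-2-carboxylate, via alkylzinc bromide 29 (not isolated)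
Conditions: 28, Zn dust, LiCl, THF, 50 °C; then 25, PdCl2(dppf) (dppf = 1,1′-bis(diphenylphosphino)ferrocene, 5 mol%), THF, 50 °C
Reagents that add atoms: none
Why: Negishi coupling: LiCl-assisted zinc insertion gives the alkylzinc bromide, and oxidative addition of zerovalent palladium into C6–Br, transmetalation and reductive elimination form the C6–CH2 bond without moving the ring alkene. The wide-bite-angle diphosphine favours reductive elimination over β-hydride elimination, and the organozinc does not attack the ketone or the esters.

Step 18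
Reactants: 30 tert-butyl (2S)-2-{2-[2,5-bis(TBS-oxy)phenyl]-2-oxoethyl}-6-[(3E)-4-methyl-5-(TBS-oxy)pent-3-en-1-yl]-2,3,4,7-tetrahydrooxepine-2-carboxylate
Product: 31 tert-butyl (2S)-2-{2-[2,5-bis(TBS-oxy)phenyl]-2-oxoethyl}-6-[(3E)-5-hydroxy-4-methylpent-3-en-1-yl]-2,3,4,7-tetrahydrooxepine-2-carboxylate
Conditions: camphorsulfonic acid (0.1 equiv), MeOH/CH2Cl2, 0 °C
Reagents that add atoms: none
Why: Acid-catalysed methanolysis removes the primary alkyl silyl ether selectively, because aryl silyl ethers cleave much more slowly under acid; the ketone and the tert-butyl ester are untouched.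

Step 19
Reactants: 31 tert-butyl (2S)-2-{2-[2,5-bis(TBS-oxy)phenyl]-2-oxoethyl}-6-[(3E)-5-hydroxy-4-methylpent-3-en-1-yl]-2,3,4,7-tetrahydrooxepine-2-carboxylate; 32 (2E)-3-(4-hydroxyphenyl)prop-2-enoic acid
Product: 33 tert-butyl (2S)-2-{2-[2,5-bis(TBS-oxy)phenyl]-2-oxoethyl}-6-[(3E)-5-{[(2E)-3-(4-hydroxyphenyl)prop-2-enoyl]oxy}-4-methylpent-3-en-1-yl]-2,3,4,7-tetrahydrooxepine-2-carboxylate
Conditions: PPh3, DIAD, THF, 0 °C → rt
Reagents that add atoms: none
Why: Mitsunobu esterification: the phosphonium-activated primary allylic alcohol is displaced (SN2) by the carboxylate of 32, which is far more acidic than its phenol, so no phenol protection is needed and no base touches the β-alkoxy ketone.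

Step 20
Reactants: 33 tert-butyl (2S)-2-{2-[2,5-bis(TBS-oxy)phenyl]-2-oxoethyl}-6-[(3E)-5-{[(2E)-3-(4-hydroxyphenyl)prop-2-enoyl]oxy}-4-methylpent-3-en-1-yl]-2,3,4,7-tetrahydrooxepine-2-carboxylate
Product: 35 (2S)-2-[2-(2,5-dihydroxyphenyl)-2-oxoethyl]-6-[(3E)-5-{[(2E)-3-(4-hydroxyphenyl)prop-2-enoyl]oxy}-4-methylpent-3-en-1-yl]-2,3,4,7-tetrahydrooxepine-2-carboxylic acid, via bis-silylated carboxylic acid 34 (not isolated)
Conditions: CF3CO2H/CH2Cl2 (1:4), anisole, 0 °C → rt; evaporation; then HF·pyridine, pyridine, THF, 0 °C → rt
Reagents that add atoms: none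
Why: Acidolysis of the tert-butyl ester (the tert-butyl cation is lost as isobutene or taken up by anisole) is followed by cleavage of the two aryl silyl ethers with acidic HF·pyridine. Neither stage is basic, so the β-alkoxy ketone is not enolised and C2 remains S.

## Compound list

1 | 5-bromopent-1-ene | C=CCCCBr | starting material
2 | di-tert-butyl oxalate | CC(C)(C)OC(=O)C(=O)OC(C)(C)C | starting material
3 | pent-4-en-1-ylmagnesium bromide | C=CCCC[Mg]Br | intermediate
4 | tert-butyl 2-oxohept-6-enoate | C=CCCCC(=O)C(=O)OC(C)(C)C | intermediate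
5 | S-ethyl ethanethioate | CC(=O)SCC | starting material
6 | 1-(ethylsulfanyl)-1-(trimethylsilyloxy)ethene | C=C(O[Si](C)(C)C)SCC | intermediate
7 | tert-butyl (2S)-2-[2-(ethylsulfanyl)-2-oxoethyl]-2-(trimethylsilyloxy)hept-6-enoate | C=CCCC[C@](O[Si](C)(C)C)(CC(=O)SCC)C(=O)OC(C)(C)C | intermediate
8 | tert-butyl (2S)-2-[2-(ethylsulfanyl)-2-oxoethyl]-2-hydroxyhept-6-enoate | C=CCCC[C@](O)(CC(=O)SCC)C(=O)OC(C)(C)C | intermediate
9 | tert-butyl (2S)-2-hydroxy-2-(2-hydroxyethyl)hept-6-enoate | C=CCCC[C@](O)(CCO)C(=O)OC(C)(C)C | intermediate
10 | tert-butyl (2S)-2-[2-(TBDPS-oxy)ethyl]-2-hydroxyhept-6-enoate | C=CCCC[C@](O)(CCO[Si](c1ccccc1)(c1ccccc1)C(C)(C)C)C(=O)OC(C)(C)C | intermediate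
11 | secondary ozonide (1,2,4-trioxolane) of 10 | C1OOC(CCC[C@](O)(CCO[Si](c2ccccc2)(c2ccccc2)C(C)(C)C)C(=O)OC(C)(C)C)O1 | intermediate
12 | tert-butyl (2S)-2-[2-(TBDPS-oxy)ethyl]-2-hydroxy-6-oxohexanoate | O=CCCC[C@](O)(CCO[Si](c1ccccc1)(c1ccccc1)C(C)(C)C)C(=O)OC(C)(C)C | intermediate
13 | tert-butyl (2S,6RS)-2-[2-(TBDPS-oxy)ethyl]-6-hydroxyoxane-2-carboxylate | OC1CCC[C@](CCO[Si](c2ccccc2)(c2ccccc2)C(C)(C)C)(C(=O)OC(C)(C)C)O1 | intermediate
14 | tert-butyl (2S,6RS)-2-[2-(TBDPS-oxy)ethyl]-6-(methanesulfonyloxy)oxane-2-carboxylate | CS(=O)(=O)OC1CCC[C@](CCO[Si](c2ccccc2)(c2ccccc2)C(C)(C)C)(C(=O)OC(C)(C)C)O1 | intermediate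
15 | tert-butyl (2S)-2-[2-(TBDPS-oxy)ethyl]-3,4-dihydro-2H-pyran-2-carboxylate | C1=CCC[C@](CCO[Si](c2ccccc2)(c2ccccc2)C(C)(C)C)(C(=O)OC(C)(C)C)O1 | intermediate
16 | tert-butyl (3S)-7,7-dibromo-3-[2-(TBDPS-oxy)ethyl]-2-oxabicyclo[4.1.0]heptane-3-carboxylate (ring-fusion epimers) | BrC1(Br)C2CC[C@](CCO[Si](c3ccccc3)(c3ccccc3)C(C)(C)C)(C(=O)OC(C)(C)C)OC12 | intermediate
17 | tert-butyl (2S,7RS)-6-bromo-2-[2-(TBDPS-oxy)ethyl]-7-methoxy-2,3,4,7-tetrahydrooxepine-2-carboxylate | BrC1=CCC[C@](CCO[Si](c2ccccc2)(c2ccccc2)C(C)(C)C)(C(=O)OC(C)(C)C)OC1OC | intermediate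
18 | tert-butyl (2S)-6-bromo-2-[2-(TBDPS-oxy)ethyl]-2,3,4,7-tetrahydrooxepine-2-carboxylate | BrC1=CCC[C@](CCO[Si](c2ccccc2)(c2ccccc2)C(C)(C)C)(C(=O)OC(C)(C)C)OC1 | intermediate
19 | tert-butyl (2S)-6-bromo-2-(2-hydroxyethyl)-2,3,4,7-tetrahydrooxepine-2-carboxylate | BrC1=CCC[C@](CCO)(C(=O)OC(C)(C)C)OC1 | intermediate
20 | tert-butyl (2S)-6-bromo-2-(2-oxoethyl)-2,3,4,7-tetrahydrooxepine-2-carboxylate | BrC1=CCC[C@](CC=O)(C(=O)OC(C)(C)C)OC1 | intermediate
21 | 2-bromobenzene-1,4-diol | Oc1ccc(O)c(Br)c1 | starting material
22 | 2-bromo-1,4-bis(TBS-oxy)benzene | CC(C)(C)[Si](C)(C)Oc1ccc(O[Si](C)(C)C(C)(C)C)c(Br)c1 | intermediate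
23 | 2,5-bis(TBS-oxy)phenylmagnesium bromide | CC(C)(C)[Si](C)(C)Oc1ccc(O[Si](C)(C)C(C)(C)C)c([Mg]Br)c1 | intermediate
24 | tert-butyl (2S)-2-{2-[2,5-bis(TBS-oxy)phenyl]-2-hydroxyethyl}-6-bromo-2,3,4,7-tetrahydrooxepine-2-carboxylate (carbinol epimers) | BrC1=CCC[C@](CC(O)c2cc(O[Si](C)(C)C(C)(C)C)ccc2O[Si](C)(C)C(C)(C)C)(C(=O)OC(C)(C)C)OC1 | intermediate
25 | tert-butyl (2S)-2-{2-[2,5-bis(TBS-oxy)phenyl]-2-oxoethyl}-6-bromo-2,3,4,7-tetrahydrooxepine-2-carboxylate | BrC1=CCC[C@](CC(=O)c2cc(O[Si](C)(C)C(C)(C)C)ccc2O[Si](C)(C)C(C)(C)C)(C(=O)OC(C)(C)C)OC1 | intermediate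
26 | 5-bromo-2-methylpent-2-ene | CC(C)=CCCBr | starting material
27 | (2E)-5-bromo-2-methylpent-2-en-1-ol | C/C(=C\CCBr)CO | intermediate
28 | [(2E)-5-bromo-2-methylpent-2-en-1-yl]oxy(tert-butyl)dimethylsilane | C/C(=C\CCBr)CO[Si](C)(C)C(C)(C)C | intermediate
29 | (3E)-4-methyl-5-(TBS-oxy)pent-3-en-1-ylzinc bromide | C/C(=C\CC[Zn]Br)CO[Si](C)(C)C(C)(C)C | intermediate
30 | tert-butyl (2S)-2-{2-[2,5-bis(TBS-oxy)phenyl]-2-oxoethyl}-6-[(3E)-4-methyl-5-(TBS-oxy)pent-3-en-1-yl]-2,3,4,7-tetrahydrooxepine-2-carboxylate | C/C(=C\CCC1=CCC[C@](CC(=O)c2cc(O[Si](C)(C)C(C)(C)C)ccc2O[Si](C)(C)C(C)(C)C)(C(=O)OC(C)(C)C)OC1)CO[Si](C)(C)C(C)(C)C | intermediate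
31 | tert-butyl (2S)-2-{2-[2,5-bis(TBS-oxy)phenyl]-2-oxoethyl}-6-[(3E)-5-hydroxy-4-methylpent-3-en-1-yl]-2,3,4,7-tetrahydrooxepine-2-carboxylate | C/C(=C\CCC1=CCC[C@](CC(=O)c2cc(O[Si](C)(C)C(C)(C)C)ccc2O[Si](C)(C)C(C)(C)C)(C(=O)OC(C)(C)C)OC1)CO | intermediate
32 | (2E)-3-(4-hydroxyphenyl)prop-2-enoic acid (4-hydroxycinnamic acid) | OC(=O)/C=C/c1ccc(O)cc1 | starting material
33 | tert-butyl (2S)-2-{2-[2,5-bis(TBS-oxy)phenyl]-2-oxoethyl}-6-[(3E)-5-{[(2E)-3-(4-hydroxyphenyl)prop-2-enoyl]oxy}-4-methylpent-3-en-1-yl]-2,3,4,7-tetrahydrooxepine-2-carboxylate | C/C(=C\CCC1=CCC[C@](CC(=O)c2cc(O[Si](C)(C)C(C)(C)C)ccc2O[Si](C)(C)C(C)(C)C)(C(=O)OC(C)(C)C)OC1)COC(=O)/C=C/c1ccc(O)cc1 | intermediate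
34 | (2S)-2-{2-[2,5-bis(TBS-oxy)phenyl]-2-oxoethyl}-6-[(3E)-5-{[(2E)-3-(4-hydroxyphenyl)prop-2-enoyl]oxy}-4-methylpent-3-en-1-yl]-2,3,4,7-tetrahydrooxepine-2-carboxylic acid | C/C(=C\CCC1=CCC[C@](CC(=O)c2cc(O[Si](C)(C)C(C)(C)C)ccc2O[Si](C)(C)C(C)(C)C)(C(=O)O)OC1)COC(=O)/C=C/c1ccc(O)cc1 | intermediate
35 | (2S)-2-[2-(2,5-dihydroxyphenyl)-2-oxoethyl]-6-[(3E)-5-{[(2E)-3-(4-hydroxyphenyl)prop-2-enoyl]oxy}-4-methylpent-3-en-1-yl]-2,3,4,7-tetrahydrooxepine-2-carboxylic acid (CNP0602535.2) | C/C(=C\CCC1=CCC[C@](CC(=O)c2cc(O)ccc2O)(C(=O)O)OC1)COC(=O)/C=C/c1ccc(O)cc1 | target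

## Step count and least certain steps

Total step count: 20. Longest linear sequence: 16 steps (1, 3 to 11, 13, 14, 17 to 20) from 1 to 35. Steps 2, 12, 15 and 16 prepare fragments.

Step 8 (key step). The most likely failure is partition of the allyl cation: loss of the C4 proton to a bromodiene or capture at C5 instead of C7, together with acid-induced loss of the silyl or tert-butyl group if the triflic acid is not fully scavenged, and thermal opening of 16 during the solvent switch. The fallback separates ring opening from acetal formation and uses neither silver nor free acid. It sets out from 15: 16 is made as before but isolated, and heating it with quinoline at about 100 °C effects the same electrocyclic opening with loss of the C4 proton to give the dienol ether tert-butyl (2S)-6-bromo-2-[2-(TBDPS-oxy)ethyl]-2,3-dihydrooxepine-2-carboxylate F1. Pyridinium p-toluenesulfonate in MeOH then protonates C4 and adds methanol at C7, the known conversion of 1-alkoxydienes into α,β-unsaturated acetals, and the route is rejoined at 17.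

Step 3. Facial discrimination may be insufficient, because the keto ester carries a tert-butyl ester and a five-carbon chain instead of the small groups for which this catalyst type is optimised, and a racemic silyl-triflate-catalysed background reaction can erode selectivity. The fallback replaces catalysis by classical resolution and sets out from 4 and 5. The lithium enolate of 5 (LiN(iPr)2, THF, −78 °C) adds to 4 to give racemic tert-butyl 2-[2-(ethylsulfanyl)-2-oxoethyl]-2-hydroxyhept-6-enoate F2. Thiophilic hydrolysis (AgNO3, 2,6-lutidine, aqueous THF) cleaves only the thioester to racemic 3-(tert-butoxycarbonyl)-3-hydroxyoct-7-enoic acid F3. Crystallisation with one enantiomer of 1-phenylethylamine (which enantiomer gives the less soluble salt of the S acid has to be found by trial) gives 1-phenylethylammonium (3S)-3-(tert-butoxycarbonyl)-3-hydroxyoct-7-enoate F4. Dilute acid releases (3S)-3-(tert-butoxycarbonyl)-3-hydroxyoct-7-enoic acid F5, and ethanethiol with a carbodiimide re-forms the thioester, so the route is rejoined at 8.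

Step 13. The hindered, basic aryl Grignard reagent may enolise the β-alkoxy aldehyde, followed by expulsion of O1 and ring opening, or addition may be slow. The fallback moves the arm to the acid oxidation level, where the adduct is a stable chelate and no alkoxide is formed. It sets out from 20: NaClO2/NaH2PO4/2-methylbut-2-ene (Pinnick oxidation) gives 2-[(2S)-6-bromo-2-(tert-butoxycarbonyl)-2,3,4,7-tetrahydrooxepin-2-yl]acetic acid F6. Carbodiimide coupling with N,O-dimethylhydroxylamine gives the Weinreb amide tert-butyl (2S)-6-bromo-2-{2-[methoxy(methyl)amino]-2-oxoethyl}-2,3,4,7-tetrahydrooxepine-2-carboxylate F7. Addition of 23 at −40 °C gives the ketone directly, and the route is rejoined at 25, bypassing 24 and step 14.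

Step 17. Oxidative addition to the cyclic, doubly substituted alkenyl bromide may be slow, and β-hydride elimination or protonolysis of the alkylzinc reagent can then dominate; zinc insertion into 28 may also be incomplete. The fallback avoids a preformed organometallic: a nickel-catalysed reductive cross-electrophile coupling of 25 with 28 (NiBr2(dme), 4,4′-di-tert-butyl-2,2′-bipyridine, Mn powder, NaI, N,N-dimethylacetamide, rt to 40 °C), a known coupling of alkenyl bromides with primary alkyl bromides that tolerates ketones and esters. It sets out from 25 and 28 and returns at 30 with no new compound (F0).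

Step 20. During acidolysis of the tert-butyl ester, protonation of the trisubstituted alkenes, solvolysis of the allylic cinnamate or tert-butylation of the phenol rings may compete. The fallback changes the carboxyl protection to a fluoride-labile group once the lactonisation-prone stages are past. It sets out from 25, which has no acid-sensitive alkene or allylic ester:
- CF3CO2H in CH2Cl2 gives (2S)-2-{2-[2,5-bis(TBS-oxy)phenyl]-2-oxoethyl}-6-bromo-2,3,4,7-tetrahydrooxepine-2-carboxylic acid F8.
- Mitsunobu esterification with 2-(trimethylsilyl)ethanol gives 2-(trimethylsilyl)ethyl (2S)-2-{2-[2,5-bis(TBS-oxy)phenyl]-2-oxoethyl}-6-bromo-2,3,4,7-tetrahydrooxepine-2-carboxylate F9.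
- The conditions of step 17 give 2-(trimethylsilyl)ethyl (2S)-2-{2-[2,5-bis(TBS-oxy)phenyl]-2-oxoethyl}-6-[(3E)-4-methyl-5-(TBS-oxy)pent-3-en-1-yl]-2,3,4,7-tetrahydrooxepine-2-carboxylate F10.
- The conditions of step 18 give 2-(trimethylsilyl)ethyl (2S)-2-{2-[2,5-bis(TBS-oxy)phenyl]-2-oxoethyl}-6-[(3E)-5-hydroxy-4-methylpent-3-en-1-yl]-2,3,4,7-tetrahydrooxepine-2-carboxylate F11.
- The conditions of step 19 give 2-(trimethylsilyl)ethyl (2S)-2-{2-[2,5-bis(TBS-oxy)phenyl]-2-oxoethyl}-6-[(3E)-5-{[(2E)-3-(4-hydroxyphenyl)prop-2-enoyl]oxy}-4-methylpent-3-en-1-yl]-2,3,4,7-tetrahydrooxepine-2-carboxylate F12.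
- Tris(dimethylamino)sulfonium difluorotrimethylsilicate in DMF at 0 °C removes the silylethyl ester and both aryl silyl ethers in one operation, and the route is rejoined at 35. The ortho-phenoxide that forms first lowers the acidity of the ketone α-hydrogens, which should limit ring opening under this mildly basic fluoride.

## Further compounds

F1 | step 8 | tert-butyl (2S)-6-bromo-2-[2-(TBDPS-oxy)ethyl]-2,3-dihydrooxepine-2-carboxylate | C1=CC[C@](CCO[Si](c2ccccc2)(c2ccccc2)C(C)(C)C)(C(=O)OC(C)(C)C)OC=C1Br
F2 | step 3 | racemic tert-butyl 2-[2-(ethylsulfanyl)-2-oxoethyl]-2-hydroxyhept-6-enoate | C=CCCCC(O)(CC(=O)SCC)C(=O)OC(C)(C)C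
F3 | step 3 | racemic 3-(tert-butoxycarbonyl)-3-hydroxyoct-7-enoic acid | C=CCCCC(O)(CC(=O)O)C(=O)OC(C)(C)C
F4 | step 3 | 1-phenylethylammonium (3S)-3-(tert-butoxycarbonyl)-3-hydroxyoct-7-enoate (one enantiomer of the amine, its stereocentre left unspecified in the SMILES) | C=CCCC[C@](O)(CC(=O)[O-])C(=O)OC(C)(C)C.CC([NH3+])c1ccccc1
F5 | step 3 | (3S)-3-(tert-butoxycarbonyl)-3-hydroxyoct-7-enoic acid | C=CCCC[C@](O)(CC(=O)O)C(=O)OC(C)(C)C
F6 | step 13 | 2-[(2S)-6-bromo-2-(tert-butoxycarbonyl)-2,3,4,7-tetrahydrooxepin-2-yl]acetic acid | BrC1=CCC[C@](CC(=O)O)(C(=O)OC(C)(C)C)OC1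
F7 | step 13 | tert-butyl (2S)-6-bromo-2-{2-[methoxy(methyl)amino]-2-oxoethyl}-2,3,4,7-tetrahydrooxepine-2-carboxylate | BrC1=CCC[C@](CC(=O)N(C)OC)(C(=O)OC(C)(C)C)OC1
F0 | step 17 | none | none
F8 | step 20 | (2S)-2-{2-[2,5-bis(TBS-oxy)phenyl]-2-oxoethyl}-6-bromo-2,3,4,7-tetrahydrooxepine-2-carboxylic acid | BrC1=CCC[C@](CC(=O)c2cc(O[Si](C)(C)C(C)(C)C)ccc2O[Si](C)(C)C(C)(C)C)(C(=O)O)OC1
F9 | step 20 | 2-(trimethylsilyl)ethyl (2S)-2-{2-[2,5-bis(TBS-oxy)phenyl]-2-oxoethyl}-6-bromo-2,3,4,7-tetrahydrooxepine-2-carboxylate | BrC1=CCC[C@](CC(=O)c2cc(O[Si](C)(C)C(C)(C)C)ccc2O[Si](C)(C)C(C)(C)C)(C(=O)OCC[Si](C)(C)C)OC1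
F10 | step 20 | 2-(trimethylsilyl)ethyl (2S)-2-{2-[2,5-bis(TBS-oxy)phenyl]-2-oxoethyl}-6-[(3E)-4-methyl-5-(TBS-oxy)pent-3-en-1-yl]-2,3,4,7-tetrahydrooxepine-2-carboxylate | C/C(=C\CCC1=CCC[C@](CC(=O)c2cc(O[Si](C)(C)C(C)(C)C)ccc2O[Si](C)(C)C(C)(C)C)(C(=O)OCC[Si](C)(C)C)OC1)CO[Si](C)(C)C(C)(C)C
F11 | step 20 | 2-(trimethylsilyl)ethyl (2S)-2-{2-[2,5-bis(TBS-oxy)phenyl]-2-oxoethyl}-6-[(3E)-5-hydroxy-4-methylpent-3-en-1-yl]-2,3,4,7-tetrahydrooxepine-2-carboxylate | C/C(=C\CCC1=CCC[C@](CC(=O)c2cc(O[Si](C)(C)C(C)(C)C)ccc2O[Si](C)(C)C(C)(C)C)(C(=O)OCC[Si](C)(C)C)OC1)CO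
F12 | step 20 | 2-(trimethylsilyl)ethyl (2S)-2-{2-[2,5-bis(TBS-oxy)phenyl]-2-oxoethyl}-6-[(3E)-5-{[(2E)-3-(4-hydroxyphenyl)prop-2-enoyl]oxy}-4-methylpent-3-en-1-yl]-2,3,4,7-tetrahydrooxepine-2-carboxylate | C/C(=C\CCC1=CCC[C@](CC(=O)c2cc(O[Si](C)(C)C(C)(C)C)ccc2O[Si](C)(C)C(C)(C)C)(C(=O)OCC[Si](C)(C)C)OC1)COC(=O)/C=C/c1ccc(O)cc1
A1 | alternative 1 | bridged bicyclic dioxolanone (acetal lactone) containing the oxepine ring, with CH2CO2H at the S quaternary bridgehead and the TBS-protected side chain on the ring alkene | O=C1O[C@H]2O[C@]1(CC(=O)O)CCC=C2CC/C=C(\C)CO[Si](C)(C)C(C)(C)C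
A2 | alternative 1 | cis-2,5-disubstituted 1,3-dioxolan-4-one from A3 and A4, with the (Z)-iodoalkenyl group on the acetal carbon and CH2CO2H on the R-configured ring carbon | O=C1O[C@H](/C(=C\CCI)CC/C=C(\C)CO[Si](C)(C)C(C)(C)C)O[C@@H]1CC(=O)O
A3 | alternative 1 | (R)-malic acid | O[C@H](CC(=O)O)C(=O)O
A4 | alternative 1 | (2Z)-5-iodo-2-[(3E)-4-methyl-5-(TBS-oxy)pent-3-en-1-yl]pent-2-enal | O=C/C(CC/C=C(\C)CO[Si](C)(C)C(C)(C)C)=C\CCI
A5 | alternative 2 | (S)-oxepine with S-ethyl thioester arm, 2-(trimethylsilyl)ethyl ester and TBS-protected coumarate side chain | C/C(=C\CCC1=CCC[C@](CC(=O)SCC)(C(=O)OCC[Si](C)(C)C)OC1)COC(=O)/C=C/c1ccc(O[Si](C)(C)C(C)(C)C)cc1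
A6 | alternative 2 | (2-methoxyethoxy)methyl ether of the S tertiary alcohol carrying the thioester arm, the silylethyl ester and the (Z)-vinylsilane with the full side chain | C/C(=C\CC/C(=C/CC[C@](CC(=O)SCC)(C(=O)OCC[Si](C)(C)C)OCOCCOC)[Si](C)(C)C)COC(=O)/C=C/c1ccc(O[Si](C)(C)C(C)(C)C)cc1
A7 | alternative 3 | fully protected (S)-oxepine (target with three TBS ethers and the 2-(trimethylsilyl)ethyl ester) | C/C(=C\CCC1=CCC[C@](CC(=O)c2cc(O[Si](C)(C)C(C)(C)C)ccc2O[Si](C)(C)C(C)(C)C)(C(=O)OCC[Si](C)(C)C)OC1)COC(=O)/C=C/c1ccc(O[Si](C)(C)C(C)(C)C)cc1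
A8 | alternative 3 | silyl-protected (Z)-hydroxy enone ester, open-chain precursor of A7 (enone drawn E) | OC/C(CC/C=C(\C)COC(=O)/C=C/c1ccc(O[Si](C)(C)C(C)(C)C)cc1)=C\CC/C(C(=O)OCC[Si](C)(C)C)=C\C(=O)c1cc(O[Si](C)(C)C(C)(C)C)ccc1O[Si](C)(C)C(C)(C)C
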